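If I divide the rate of first end groups + links → side product by the rate of released group → by-product carried off, and take the exchange step as balanced, the released group is proportional to first end groups × second end groups / links. First end groups and time then drop out, and the rate of side product over the rate of by-product carried off equals c·L·L/B, with L the links, B the second end groups and c a lumped constant.

| flask | first end groups | second end groups | remark | time |
|---|---|---|---|---|
| Tuesday's | 0.50 M | 0.98 M | run made earlier |  |
| Wednesday's | 2 M | 0.98 M | run made earlier |  |
| Thursday's | 1 M | 2 M | run made earlier |  |
| flask | 1.0 M | 0.980 M |  | 50 min |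

- Tuesday's (time / min: links / %, side product / %): 5.00: 76.8, 22.8; 8.00: 76.4, 22.4; 12.0: 76.1, 22.9; 20.0: 76.9, 22.0; 40.0: 77.4, 22.1; 60.0: 76.7, 23.9
- Wednesday's (time / min: links / %, side product / %): 5.00: 10.2, 77.4; 8.00: 5.8, 84.9; 12.0: 5.4, 89.7; 20.0: 1.4, 93.6; 40.0: 0.1, 95.9; 60.0: 0.2, 97.7
- Thursday's (time / min: links / %, side product / %): 5.00: 65.5, 33.4; 10.0: 65.4, 34.8; 15.0: 64.2, 34.9; 30.0: 66.2, 34.1; 60.0: 65.8, 34.8

(scatter of a reading: 0.5 percentage points)

- percentages count the first end groups that a species holds: one side product counts as two
- steps under discussion: released group -> by-product carried off; first end groups + second end groups <-> links + released group; first end groups + links -> side product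

- the links standing at 50 min, as a percentage of the first end groups charged
- the side product standing at 50 min, as a percentage of the first end groups charged

Take a run that ends with its first end groups used up and its released group carried off, with charges a and b and a share y of a in links. I apply the ratio to the whole run, using end values, so c is a rough average:

S = (1 − y)/(1 + y), side product per by-product carried off

f = 1 − (1 + y)·a/(2·b), share of second end groups left

S = N·y·y/f

Here N = c·a·a/b. Tuesday's plateau, y = 76.7%, gives c = 0.482 L mol⁻¹. Thursday's, y = 65.4%, gives 0.573 L mol⁻¹. I take 0.527 L mol⁻¹.

For the flask, the selectivity factor, the ratio c·L·L/B taken at L = a and B = b, is N = 0.538. N alone is not enough, since the flask's a/b is twice Tuesday's, so f stays in. The gap S − N·y·y/f is 0.127 at y = 0.400 and −0.240 at y = 0.5. Interpolating gives 43.5% links and 56.5% side product.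

The forecast, holding that “selectivity depends on concentration”, gives 45% and 55%, 1.5 percentage points more links than mine.

The flask gives 45.6% links and 54.4% side product, 2.1 points more links than my reckoning. First end groups, the limiting reagent, stand at 0%, with 26% of the second end groups left. With y = 45.6% in the rule, N·y·y/f is 0.434, more than S at 0.374.

    released group → by-product carried off (k = 0.0175 s⁻¹)
    first end groups + second end groups ⇌ links + released group (K = 1.20, k = 1.94 L mol⁻¹ s⁻¹)
    first end groups + links → side product (k = 0.0120 L mol⁻¹ s⁻¹)

With 0.60 M of first end groups, N is 0.194, and the gap runs from 0.0242 at y = 0.667 to −0.0215 at y = 0.7, which gives 68.4% links. That neighbouring flask gives 70.1% links and 29.9% side product.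

(The data stem from a simulated flask from invented constants.)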